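**Retrosynthetic overview**
1. (6S)-ε,ψ-Carotene ⇒ Wittig at C11=C12: (S)-ε-C15 phosphonium salt + C25 aldehyde (apo-12'-lycopenal).
2. C25 aldehyde ⇒ Wittig at C11'=C12': ψ-C15 phosphonium salt + symmetrical C10 dialdehyde.
3. Both C15 salts ⇒ the same one-pot C2 homologation of a C13 methyl ketone (vinyl Grignard, then Ph3P·HBr with allylic transposition).
4. The cyclic C13 ketone (S)-α-ionone ⇒ acyclic pseudoionone by a catalytic enantioselective H+-initiated C1–C6 closure with loss of H-4, a laboratory copy of lycopene ε-cyclase. Pseudoionone therefore feeds both end groups.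
5. Ring order: there is one ring only (ring A, the ε ring). It is closed in step 1 together with the only stereocentre, C6.

**Assumptions**
- The target SMILES decodes as 6S (priorities C5 > C1 > C7 > H) with every chain C=C E, so the route is planned for (6S)-ε,ψ-carotene.
- Carotenoid numbering is used for all intermediates: ring C1–C6, chain C7–C15, primes for the ψ half.
- Pseudoionone 1 is used as the single (3E,5E) isomer; a technical E/Z mixture would be fractionally distilled first.
- The sense of induction of the chiral acid in step 1 cannot be predicted. Both antipodes are equally accessible; the one that delivers levorotatory (S)-α-ionone in a test run is used.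

**Route**

Step 1
Reactants: 1 (3E,5E)-pseudoionone
Product: 3 (S)-(−)-α-ionone, via ring cation 2 (not isolated)
Conditions: IDPi HN[P(=NSO2CF3)(O2C20H10Ar2)]2, Ar = 3,5-(CF3)2C6H3, O2C20H10Ar2 = 3,3'-diaryl-1,1'-binaphthalene-2,2'-diolate (5 mol %, enantiomer that gives the (S) ketone), (CF3)3COH/CH2Cl2 4:1, 0 °C, 48 h, stopped at full conversion; Et3N quench
Reagents that add atoms: none
Why: Proposed new method: the strong, confined chiral Brønsted acid protonates C2 of the isolated Me2C=CH unit (the only π bond not deactivated by the H-bonded carbonyl), the chain folds into a chair-like array inside the chiral anion pocket so that C1 is attacked by one face of the 5E alkene at C6 (the γ-carbon of the dienone, which gives the tertiary C5 cation 2 and fixes C6 as S), and the anion then removes H-4 to give the kinetic, non-conjugated ring alkene, the same H+ addition, C1–C6 closure and H-4 loss as in lycopene ε-cyclase; the closest known reaction types are the racemic H3PO4 cyclisation of pseudoionone to α-ionone and imidodiphosphorimidate-catalysed enantioselective proton-initiated polyene cyclisations of unactivated trisubstituted alkenes in fluorinated alcohols.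

Step 2
Reactants: 3 (S)-α-ionone; 4 vinylmagnesium bromide; 5 triphenylphosphine hydrobromide
Product: 8 (S)-ε-C15 salt [(2E,4E)-3-methyl-5-[(1S)-2,6,6-trimethylcyclohex-2-en-1-yl]penta-2,4-dien-1-yl]triphenylphosphonium bromide, via magnesium alkoxide 6 (not isolated), via vinyl-α-ionol 7 (not isolated)
Conditions: CH2=CHMgBr (1.2 equiv), THF, −20 → 0 °C, 1 h; then in the same flask HBr (33 % in AcOH, 1.2 equiv), Ph3P·HBr (1.1 equiv), MeOH, 0 °C → rt, 16 h; precipitate and recrystallise from CH2Cl2/EtOAc (removes the 9Z salt, can raise ee)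
Reagents that add atoms: vinylmagnesium bromide, C=C[Mg]Br; triphenylphosphine hydrobromide, [Br-].[PH+](c1ccccc1)(c1ccccc1)c1ccccc1
Why: Grignard 1,2-addition gives the tertiary bis-allylic carbinol (its C9 epimers do not matter because C9 becomes sp2), which acid ionises to a pentadienyl cation that Ph3P traps at the unhindered C11 terminus (SN1' phosphonium salt formation, 9E favoured), while C6 is never part of the reacting π system and keeps its configuration.

Step 3
Reactants: 1 (3E,5E)-pseudoionone; 4 vinylmagnesium bromide; 5 triphenylphosphine hydrobromide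
Product: 11 ψ-C15 salt [(2E,4E,6E)-3,7,11-trimethyldodeca-2,4,6,10-tetraen-1-yl]triphenylphosphonium bromide, via magnesium alkoxide 9 (not isolated), via vinyl-ψ-ionol 10 (not isolated)
Conditions: CH2=CHMgBr (1.2 equiv), THF, −20 → 0 °C, 1 h; then in the same flask HBr (33 % in AcOH, 1.2 equiv), Ph3P·HBr (1.1 equiv), MeOH, 0 °C → rt, 16 h; precipitate and recrystallise from CH2Cl2/EtOAc (all-E salt)
Reagents that add atoms: vinylmagnesium bromide, C=C[Mg]Br; triphenylphosphine hydrobromide, [Br-].[PH+](c1ccccc1)(c1ccccc1)c1ccccc1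
Why: The same Grignard 1,2-addition and SN1' phosphonium salt formation as in step 2, with Ph3P capturing the delocalised cation at its primary terminus faster than the mild acid can touch the isolated prenyl alkene, and with no stereocentre left in the product.

Step 4
Reactants: 11 ψ-C15 salt; 12 (2E,4E,6E)-2,7-dimethylocta-2,4,6-trienedial
Product: 15 all-E apo-12'-lycopenal (2E,4E,6E,8E,10E,12E,14E)-2,7,11,15,19-pentamethylicosa-2,4,6,8,10,12,14,18-octaenal, via ψ-C15 ylide 13 (not isolated), via 11'Z aldehyde 14 (not isolated)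
Conditions: 12 (1.5 equiv), NaOMe (1.05 equiv, added slowly), CH2Cl2/MeOH, −10 → 0 °C, N2, dark; then heptane, 90 °C, 2 h; chromatography (excess 12 recovered), crystallise
Reagents that add atoms: (2E,4E,6E)-2,7-dimethylocta-2,4,6-trienedial, O=C/C(C)=C/C=C/C=C(C)/C=O
Why: Wittig olefination that stops at the mono stage because the product aldehyde has lost the activating second formyl group and 12 is in excess, and the sterically hindered 11'Z isomer 14 relaxes thermally to the all-E polyene.

Step 5
Reactants: 8 (S)-ε-C15 salt; 15 all-E apo-12'-lycopenal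
Product: 18 (6S)-ε,ψ-carotene, via ε-C15 ylide 16 (not isolated), via 11Z-δ-carotene 17 (not isolated)
Conditions: NaOMe (1.2 equiv), CH2Cl2/MeOH, 0 °C → rt, N2, dark; then heptane, reflux, 6 h; filtration through deactivated alumina, crystallise from CH2Cl2/MeOH
Reagents that add atoms: none
Why: Wittig olefination of a semi-stabilised allylic ylide with a polyenal closes C11=C12, the hindered 11Z isomer 17 isomerises thermally to all-E, no new stereocentre is formed, and H-6 is not acidic enough for NaOMe, so 6S is retained.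

**Compound list**
1 | (3E,5E)-pseudoionone, (3E,5E)-6,10-dimethylundeca-3,5,9-trien-2-one | CC(C)=CCC/C(C)=C/C=C/C(C)=O | starting material
2 | tertiary C5 ring cation, 1,3,3-trimethyl-2-[(E)-3-oxobut-1-enyl]cyclohexyl cation with the C6 geometry of 3, ion-paired with the catalyst anion | CC(=O)/C=C/[C@@H]1[C+](C)CCCC1(C)C | intermediate
3 | (S)-(−)-α-ionone, (3E)-4-[(1S)-2,6,6-trimethylcyclohex-2-en-1-yl]but-3-en-2-one | CC(=O)/C=C/[C@@H]1C(C)=CCCC1(C)C | intermediate
4 | vinylmagnesium bromide | C=C[Mg]Br | starting material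
5 | triphenylphosphine hydrobromide | [Br-].[PH+](c1ccccc1)(c1ccccc1)c1ccccc1 | starting material
6 | bromomagnesium alkoxide of 7 (C9 epimers) | C=CC(C)(O[Mg]Br)/C=C/[C@@H]1C(C)=CCCC1(C)C | intermediate
7 | vinyl-α-ionol, (4E)-3-methyl-5-[(1S)-2,6,6-trimethylcyclohex-2-en-1-yl]penta-1,4-dien-3-ol (C9 epimers) | C=CC(C)(O)/C=C/[C@@H]1C(C)=CCCC1(C)C | intermediate
8 | (S)-ε-C15 salt, [(2E,4E)-3-methyl-5-[(1S)-2,6,6-trimethylcyclohex-2-en-1-yl]penta-2,4-dien-1-yl]triphenylphosphonium bromide | [Br-].c1ccccc1[P+](c1ccccc1)(c1ccccc1)C/C=C(C)/C=C/[C@@H]1C(C)=CCCC1(C)C | intermediate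
9 | bromomagnesium alkoxide of 10 (racemic) | CC(C)=CCC/C(C)=C/C=C/C(C)(O[Mg]Br)C=C | intermediate
10 | vinyl-ψ-ionol, (4E,6E)-3,7,11-trimethyldodeca-1,4,6,10-tetraen-3-ol (racemic) | CC(C)=CCC/C(C)=C/C=C/C(C)(O)C=C | intermediate
11 | ψ-C15 salt, [(2E,4E,6E)-3,7,11-trimethyldodeca-2,4,6,10-tetraen-1-yl]triphenylphosphonium bromide | CC(C)=CCC/C(C)=C/C=C/C(C)=C/C[P+](c1ccccc1)(c1ccccc1)c1ccccc1.[Br-] | intermediate
12 | C10 dialdehyde, (2E,4E,6E)-2,7-dimethylocta-2,4,6-trienedial | O=C/C(C)=C/C=C/C=C(C)/C=O | starting material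
13 | ψ-C15 ylide, [(2E,4E,6E)-3,7,11-trimethyldodeca-2,4,6,10-tetraenylidene]triphenylphosphorane | CC(C)=CCC/C(C)=C/C=C/C(C)=C/C=P(c1ccccc1)(c1ccccc1)c1ccccc1 | intermediate
14 | 11'Z isomer of 15, (2E,4E,6E,8Z,10E,12E,14E)-2,7,11,15,19-pentamethylicosa-2,4,6,8,10,12,14,18-octaenal | CC(C)=CCC/C(C)=C/C=C/C(C)=C/C=C\C(C)=C\C=C\C=C(C)\C=O | intermediate
15 | all-E apo-12'-lycopenal, (2E,4E,6E,8E,10E,12E,14E)-2,7,11,15,19-pentamethylicosa-2,4,6,8,10,12,14,18-octaenal | CC(C)=CCC/C(C)=C/C=C/C(C)=C/C=C/C(C)=C/C=C/C=C(C)/C=O | intermediate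
16 | ε-C15 ylide, [(2E,4E)-3-methyl-5-[(1S)-2,6,6-trimethylcyclohex-2-en-1-yl]penta-2,4-dienylidene]triphenylphosphorane | c1ccccc1P(c1ccccc1)(c1ccccc1)=C/C=C(C)/C=C/[C@@H]1C(C)=CCCC1(C)C | intermediate
17 | (6S,11Z)-ε,ψ-carotene | CC(C)=CCC/C(C)=C/C=C/C(C)=C/C=C/C(C)=C/C=C/C=C(C)/C=C\C=C(C)\C=C\[C@@H]1C(C)=CCCC1(C)C | intermediate
18 | (6S)-ε,ψ-carotene, all-E (CNP0405345.2) | CC(C)=CCC/C(C)=C/C=C/C(C)=C/C=C/C(C)=C/C=C/C=C(C)/C=C/C=C(C)/C=C/[C@@H]1C(C)=CCCC1(C)C | target

**Totals**
Total steps: 5. Longest linear sequence: 3 (1 → 3 → 8 → 18; the branch 1 → 11 → 15 → 18 is equally long).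

**Three steps most likely to fail**

Step 1.
- Risks: the ketone may buffer the acid and make turnover slow, the ee may be low, and cation 2 may leak to achiral β-ionone or to the exocyclic γ isomer.
- Fallback: starting from 1, the same ring closure is run without asymmetric induction (85 % H3PO4, 30 °C) to give racemic α-ionone F1. Its enantiomers are then separated by preparative chromatography on cellulose tris(3,5-dimethylphenylcarbamate). The levorotatory (S) enantiomer is 3, where the route is rejoined.

Step 2.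
- Risks: the Grignard reagent may enolise 3, the cation may lose H-6 to give a retro hydrocarbon, the 9Z salt may form, and the magnesium salts may hinder crystallisation in the one-pot mode.
- Fallback: starting from 3, the C2 unit is brought in by a Horner–Wadsworth–Emmons reaction with triethyl phosphonoacetate and NaH in THF. This gives ethyl (2E,4E)-(S)-α-ionylideneacetate F2, and the 9Z ester is removed by chromatography. Reduction with iBu2AlH in toluene at −78 °C gives (2E,4E)-(S)-α-ionylideneethanol F3. This primary allylic alcohol reacts with 5 in MeOH at room temperature to give 8, where the route is rejoined.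

Step 4.
- Risk: double olefination of 12 to lycopene, which would also cost material in the separation.
- Fallback: starting from 12, one formyl group is masked with HC(OMe)3 (1 equiv) and catalytic TsOH in MeOH, giving the C10 dialdehyde mono(dimethyl acetal) F4. Unreacted 12 and the bis-acetal are recycled. Ylide 13, made from 11 with NaOMe, can then react only once and gives apo-12'-lycopenal dimethyl acetal F5. Catalytic TsOH in aqueous acetone releases 15, where the route is rejoined.

**Further compounds**
F1 | step 1 | racemic α-ionone, (3E)-4-(2,6,6-trimethylcyclohex-2-en-1-yl)but-3-en-2-one | CC(=O)/C=C/C1C(C)=CCCC1(C)C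
F2 | step 2 | ethyl (2E,4E)-3-methyl-5-[(1S)-2,6,6-trimethylcyclohex-2-en-1-yl]penta-2,4-dienoate | CCOC(=O)/C=C(C)/C=C/[C@@H]1C(C)=CCCC1(C)C
F3 | step 2 | (2E,4E)-3-methyl-5-[(1S)-2,6,6-trimethylcyclohex-2-en-1-yl]penta-2,4-dien-1-ol | OC/C=C(C)/C=C/[C@@H]1C(C)=CCCC1(C)C
F4 | step 4 | (2E,4E,6E)-8,8-dimethoxy-2,7-dimethylocta-2,4,6-trienal | COC(OC)/C(C)=C/C=C/C=C(C)/C=O
F5 | step 4 | apo-12'-lycopenal dimethyl acetal, (2E,4E,6E,8E,10E,12E,14E)-1,1-dimethoxy-2,7,11,15,19-pentamethylicosa-2,4,6,8,10,12,14,18-octaene | CC(C)=CCC/C(C)=C/C=C/C(C)=C/C=C/C(C)=C/C=C/C=C(C)/C(OC)OC
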